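**Plan** (TBS = tert-butyldimethylsilyl, TBSO = tert-butyldimethylsilyloxy; C1–C8 = bicyclo[3.2.1]octane numbering of the target)

- Enabling feature: the six-membered ring C1–C2–C3–C4–C5–C8 is a 5-styrylresorcinol held in its diketo form, because C1 and C5 are tied by the C6–C7 bridge and, as bridgeheads, cannot enolise.
- Cuts, in retrosynthetic order: four O–Si bonds; then C3=C4 (aldol condensation) and C1–C2 (acylation), as in a polyketide resorcinol, which removes a two-carbon acetyl unit and leaves a 2-cinnamoyl-3,4-diarylcyclopentanone.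
- Further cuts: the exocyclic C–C bond of the cinnamoyl arm and the C6–aryl bond (conjugate addition–aldol on a 4-arylcyclopentenone); then the C7–aryl bond (allylic arylation of a chiral-pool cyclopentenyl acetate).
- Forward order: cyclopentene → cyclopentenone → all-trans cyclopentanone (the five-membered ring C1, C7, C6, C5, C8) → six-membered ring closed across its two α-carbons → desilylation.
- Stereochemistry: C7 from the acetate carbon of the chiral-pool monoacetate by inversion; C6 by anti conjugate addition; C1 and C5 by the ring closure, steered to the face anti to the 3,5-bis(TBSO)phenyl group.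

Key step: step 7

Remark: β-dicarbonyl compounds 14 and 15 are written as keto forms although they will be largely enolised; the carbinol centre of 13 is left undefined because step 6 removes it.

**Step 1**
Reactants: 1 5-bromobenzene-1,3-diol
Product: 2 1-bromo-3,5-bis(TBSO)benzene
Conditions: TBSCl (2.4 equiv), imidazole (5 equiv), DMF, 0 °C → rt
Reagents that add atoms: tert-butyldimethylsilyl chloride, CC(C)(C)[Si](C)(C)Cl
Why: Standard phenol silylation masks both acidic OH groups for the later Grignard and dianion chemistry and installs the bulky meta substituents that later bias the ring closure.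

**Step 2**
Reactants: 3 (E)-3-(4-hydroxyphenyl)prop-2-enal
Product: 4 (E)-3-[4-(TBSO)phenyl]prop-2-enal
Conditions: TBSCl (1.2 equiv), imidazole (2.5 equiv), CH2Cl2, 0 °C → rt
Reagents that add atoms: tert-butyldimethylsilyl chloride, CC(C)(C)[Si](C)(C)Cl
Why: Phenol silylation under mild base leaves the enal and its E geometry untouched.

**Step 3**
Reactants: 5 (4-bromophenoxy)(tert-butyl)dimethylsilane; 6 (1S,4R)-4-hydroxycyclopent-2-en-1-yl acetate [(1R,4S)-cis-4-acetoxycyclopent-2-en-1-ol]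
Product: 9 (1R,4R)-4-[4-(TBSO)phenyl]cyclopent-2-en-1-ol, via aryllithium 7 (not isolated), via lithium aryltrimethoxyborate 8 (not isolated)
Conditions: 5, n-BuLi, THF, −78 °C; B(OMe)3, −78 → 0 °C; then 6, NiCl2(PPh3)2 (10 mol%), NaI, t-BuCN, THF, rt → 45 °C
Reagents that add atoms: none
Why: Nickel-catalysed allylic arylation with an aryl borate should replace the acetate at its own carbon with overall inversion (π-allylnickel formed anti to acetate, aryl delivered from the metal face), so the aryl group ends up trans to the hydroxyl and the future C7 is set as R from the chiral pool.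

**Step 4**
Reactants: 9 (1R,4R)-4-[4-(TBSO)phenyl]cyclopent-2-en-1-ol
Product: 10 (4R)-4-[4-(TBSO)phenyl]cyclopent-2-en-1-one
Conditions: MnO2 (15 equiv), CH2Cl2, rt
Reagents that add atoms: none
Why: Allylic alcohol oxidation with MnO2 is neutral, so the γ-benzylic stereocentre should not epimerise and the double bond should not move into conjugation with the arene.

**Step 5**
Reactants: 2 1-bromo-3,5-bis(TBSO)benzene; 10 (4R)-4-[4-(TBSO)phenyl]cyclopent-2-en-1-one; 4 (E)-3-[4-(TBSO)phenyl]prop-2-enal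
Product: 13 (2S,3S,4R)-3-[3,5-bis(TBSO)phenyl]-4-[4-(TBSO)phenyl]-2-{(E)-1-hydroxy-3-[4-(TBSO)phenyl]prop-2-en-1-yl}cyclopentan-1-one (both carbinol epimers), via arylmagnesium bromide 11 (not isolated), via bromomagnesium enolate 12 (not isolated)
Conditions: 2, Mg, THF, 40 °C; then 10 (0.95 equiv), CuBr·SMe2 (10 mol%), THF, −78 → −40 °C; then 4 (1.3 equiv), −78 °C; aq NH4Cl
Reagents that add atoms: none
Why: Copper-catalysed conjugate addition of 11 should occur anti to the aryl group of 10, and the regiodefined enolate 12 should add to aldehyde 4 anti to the new aryl group (three-component conjugate addition–aldol coupling), giving the all-trans cyclopentanone.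

**Step 6**
Reactants: 13 the aldol from step 5
Product: 14 (2R,3S,4R)-3-[3,5-bis(TBSO)phenyl]-4-[4-(TBSO)phenyl]-2-{(E)-3-[4-(TBSO)phenyl]prop-2-enoyl}cyclopentan-1-one
Conditions: Dess–Martin periodinane (1.3 equiv), CH2Cl2, 0 °C → rt
Reagents that add atoms: none
Why: Dess–Martin oxidation of the β-hydroxy ketone should give the β-diketone without touching silyl ethers or alkenes; C2 becomes a freely equilibrating centre that rests trans to its aryl neighbour.

**Step 7**
Reactants: 14 the β-diketone from step 6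
Product: 16 (1R,5S,6S,7S)-6-[3,5-bis(TBSO)phenyl]-7-[4-(TBSO)phenyl]-4-{(E)-2-[4-(TBSO)phenyl]ethenyl}bicyclo[3.2.1]oct-3-ene-2,8-dione, via triketone 15 (not isolated)
Conditions: LiN(iPr)2 (2.3 equiv), THF, −78 → 0 °C; MeC(O)N(OMe)Me (1.3 equiv), −78 → −10 °C; then TsOH·H2O (4.0 equiv, 0.4 equiv over the bases), solvent exchange to PhMe, 4 Å MS, 80 °C, same flask
Reagents that add atoms: N-methoxy-N-methylacetamide, CC(=O)N(C)OC
Why: Two equivalents of amide base turn 14 into its 1,3-dianion, whose only carbanionic site is ring carbon C5 of the cyclopentanone (the cinnamoyl group has no α-hydrogen), and this carbon attacks the Weinreb amide to give triketone 15 on acidification (γ-acylation of a β-diketone dianion, the Harris-type triketone synthesis). Under TsOH the terminal enol of the new acetyl group adds to the protonated cinnamoyl carbonyl and the tertiary, doubly allylic carbinol loses water toward the only non-bridgehead α-carbon; the closest known reaction types are the Collie-type aldol cyclisation of 1,3,5-triketones to resorcinols and the acid-catalysed bridged aldol condensation of cis-1,3-diacylcyclopentanes. The six-membered ring closes in a 6-(enolendo)-exo-trig mode across the two α-carbons of the cyclopentanone and stops at the ene-dione, because both carbons between the carbonyls are now bridgeheads of a bicyclo[3.2.1]octane and cannot enolise toward a resorcinol. C1 and C5 are set by the closure itself: both are epimerisable in 15, the bridge can form only when the two acyl groups are cis, and the fixed aryl-bearing centres C6 and C7 decide on which face this happens. The face syn to the slim 4-(TBSO)phenyl group and anti to the 3,5-bis(TBSO)phenyl group should be preferred, since it keeps the cinnamoyl group trans to its aryl neighbour and puts the bulkier arene exo. The step needs C5 over C2 or O acylation (secured by the dianion and the stable Weinreb adduct) and aldol over oxa-Michael or C-Michael closure onto the enone (these are reversible under acid, whereas dehydration is pulled by the sieves).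

**Step 8**
Reactants: 16 the tetrasilyl ether from step 7
Product: 17 (1R,5S,6S,7S)-6-(3,5-dihydroxyphenyl)-7-(4-hydroxyphenyl)-4-[(E)-2-(4-hydroxyphenyl)ethenyl]bicyclo[3.2.1]oct-3-ene-2,8-dione
Conditions: Bu4NF (4.4 equiv), AcOH (4.4 equiv), THF, 0 °C
Reagents that add atoms: none
Why: Acetic-acid-buffered fluoride should cleave the four aryl silyl ethers without forming alkoxide or hydroxide that could open the non-enolisable β-diketone by retro-Claisen cleavage; no stereocentre is touched.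

**Compound list**

1 | 5-bromobenzene-1,3-diol | Oc1cc(O)cc(Br)c1 | starting material
2 | 1-bromo-3,5-bis(TBSO)benzene | CC(C)(C)[Si](C)(C)Oc1cc(Br)cc(O[Si](C)(C)C(C)(C)C)c1 | intermediate
3 | (E)-3-(4-hydroxyphenyl)prop-2-enal | O=C/C=C/c1ccc(O)cc1 | starting material
4 | (E)-3-[4-(TBSO)phenyl]prop-2-enal | O=C/C=C/c1ccc(O[Si](C)(C)C(C)(C)C)cc1 | intermediate
5 | (4-bromophenoxy)(tert-butyl)dimethylsilane | CC(C)(C)[Si](C)(C)Oc1ccc(Br)cc1 | starting material
6 | (1S,4R)-4-hydroxycyclopent-2-en-1-yl acetate | O[C@@H]1C[C@H](OC(C)=O)C=C1 | starting material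
7 | [4-(TBSO)phenyl]lithium | [Li]c1ccc(O[Si](C)(C)C(C)(C)C)cc1 | intermediate (not isolated)
8 | lithium [4-(TBSO)phenyl]trimethoxyborate | [Li+].CO[B-](OC)(OC)c1ccc(O[Si](C)(C)C(C)(C)C)cc1 | intermediate (not isolated)
9 | (1R,4R)-4-[4-(TBSO)phenyl]cyclopent-2-en-1-ol | O[C@@H]1C[C@@H](c2ccc(O[Si](C)(C)C(C)(C)C)cc2)C=C1 | intermediate
10 | (4R)-4-[4-(TBSO)phenyl]cyclopent-2-en-1-one | O=C1C[C@@H](c2ccc(O[Si](C)(C)C(C)(C)C)cc2)C=C1 | intermediate
11 | [3,5-bis(TBSO)phenyl]magnesium bromide | Br[Mg]c1cc(O[Si](C)(C)C(C)(C)C)cc(O[Si](C)(C)C(C)(C)C)c1 | intermediate (not isolated)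
12 | bromomagnesium (3S,4R)-3-[3,5-bis(TBSO)phenyl]-4-[4-(TBSO)phenyl]cyclopent-1-en-1-olate | Br[Mg]OC1=C[C@@H](c2cc(O[Si](C)(C)C(C)(C)C)cc(O[Si](C)(C)C(C)(C)C)c2)[C@H](c2ccc(O[Si](C)(C)C(C)(C)C)cc2)C1 | intermediate (not isolated)
13 | (2S,3S,4R)-3-[3,5-bis(TBSO)phenyl]-4-[4-(TBSO)phenyl]-2-{(E)-1-hydroxy-3-[4-(TBSO)phenyl]prop-2-en-1-yl}cyclopentan-1-one, carbinol epimers | OC(/C=C/c1ccc(O[Si](C)(C)C(C)(C)C)cc1)[C@H]1C(=O)C[C@@H](c2ccc(O[Si](C)(C)C(C)(C)C)cc2)[C@@H]1c1cc(O[Si](C)(C)C(C)(C)C)cc(O[Si](C)(C)C(C)(C)C)c1 | intermediate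
14 | (2R,3S,4R)-3-[3,5-bis(TBSO)phenyl]-4-[4-(TBSO)phenyl]-2-{(E)-3-[4-(TBSO)phenyl]prop-2-enoyl}cyclopentan-1-one | O=C(/C=C/c1ccc(O[Si](C)(C)C(C)(C)C)cc1)[C@H]1C(=O)C[C@@H](c2ccc(O[Si](C)(C)C(C)(C)C)cc2)[C@@H]1c1cc(O[Si](C)(C)C(C)(C)C)cc(O[Si](C)(C)C(C)(C)C)c1 | intermediate
15 | (3S,4S)-2-acetyl-4-[3,5-bis(TBSO)phenyl]-3-[4-(TBSO)phenyl]-5-{(E)-3-[4-(TBSO)phenyl]prop-2-enoyl}cyclopentan-1-one, C2 and C5 epimerisable | O=C(/C=C/c1ccc(O[Si](C)(C)C(C)(C)C)cc1)C1C(=O)C(C(C)=O)[C@@H](c2ccc(O[Si](C)(C)C(C)(C)C)cc2)[C@@H]1c1cc(O[Si](C)(C)C(C)(C)C)cc(O[Si](C)(C)C(C)(C)C)c1 | intermediate (not isolated)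
16 | (1R,5S,6S,7S)-6-[3,5-bis(TBSO)phenyl]-7-[4-(TBSO)phenyl]-4-{(E)-2-[4-(TBSO)phenyl]ethenyl}bicyclo[3.2.1]oct-3-ene-2,8-dione | O=C1C=C(/C=C/c2ccc(O[Si](C)(C)C(C)(C)C)cc2)[C@H]2C(=O)[C@@H]1[C@@H](c1ccc(O[Si](C)(C)C(C)(C)C)cc1)[C@@H]2c1cc(O[Si](C)(C)C(C)(C)C)cc(O[Si](C)(C)C(C)(C)C)c1 | intermediate
17 | (1R,5S,6S,7S)-6-(3,5-dihydroxyphenyl)-7-(4-hydroxyphenyl)-4-[(E)-2-(4-hydroxyphenyl)ethenyl]bicyclo[3.2.1]oct-3-ene-2,8-dione | O=C1C=C(/C=C/c2ccc(O)cc2)[C@H]2C(=O)[C@@H]1[C@@H](c1ccc(O)cc1)[C@@H]2c1cc(O)cc(O)c1 | target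

**Totals**

Total step count: 8. Longest linear sequence: 6 steps (steps 3 to 8).

**Steps most likely to fail**

1. Step 7. The closure may stall at the doubly enolised triketone: both α-carbons must return to the keto form with their acyl groups cis, and aldol addition to a conjugated, hindered ketone is only weakly downhill. The acetyl donor may also quench the dianion by proton transfer, material may be held in reversible Michael-type closures onto the cinnamoyl enone, or the bridge may form on the wrong face. Fallback: close the ring onto an aldehyde and add the styryl arm afterwards. It sets out from enone 10 and Grignard reagent 11. Enolate 12 is trapped with 2,2,2-trifluoroethyl formate instead of aldehyde 4 to give (1S,2S,3R)-2-[3,5-bis(TBSO)phenyl]-3-[4-(TBSO)phenyl]-5-oxocyclopentane-1-carbaldehyde F1. Its dianion is acetylated at C4 with MeC(O)N(OMe)Me as in step 7, and the resulting (4S,5S)-3-acetyl-5-[3,5-bis(TBSO)phenyl]-4-[4-(TBSO)phenyl]-2-oxocyclopentane-1-carbaldehyde F2 is cyclised without isolation (TsOH·H2O, PhMe, 4 Å MS) to (1R,5R,6S,7S)-6-[3,5-bis(TBSO)phenyl]-7-[4-(TBSO)phenyl]bicyclo[3.2.1]oct-3-ene-2,8-dione F3; an aldehyde is a far better aldol acceptor than the cinnamoyl ketone. Hydroboration of purchased tert-butyl(4-ethynylphenoxy)dimethylsilane (pinacolborane, Cp2Zr(H)Cl cat.) gives (E)-2-{2-[4-(TBSO)phenyl]ethenyl}-4,4,5,5-tetramethyl-1,3,2-dioxaborolane F4. This is added to the enone of F3 under base-free rhodium catalysis ([Rh(cod)OH]2, dioxane/H2O, 40 °C) to give the 3,4-dihydro derivative of 16, F5. Aerobic α,β-dehydrogenation (Pd(O2CCF3)2, DMSO, O2, AcOH, 80 °C) restores the C3=C4 double bond, and the route is rejoined at 16.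

2. Step 5. The Grignard reagent may add 1,2 to the enone or deprotonate its γ-benzylic position, enolate 12 may equilibrate by proton transfer before the aldehyde arrives, or the aldolate may undergo retro-aldol cleavage or dehydration on warming. Fallback: separate the conjugate addition from the aldol reaction. Setting out from 10 and 11, the copper-catalysed addition is run with Me3SiCl present and the enolate is isolated as {[(3S,4R)-3-[3,5-bis(TBSO)phenyl]-4-[4-(TBSO)phenyl]cyclopent-1-en-1-yl]oxy}trimethylsilane F6. A Mukaiyama aldol addition to aldehyde 4 (BF3·OEt2, CH2Cl2, −78 °C) then gives 13, where the route is rejoined.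

3. Step 3. The aryl group may be delivered to the other allyl terminus (giving the 2-arylcyclopent-3-enol), or stereochemical fidelity may be eroded through the π-allyl intermediate. Fallback: enone transposition on the chiral-pool siloxy enone. Setting out from bromide 5 (as aryllithium 7), CuI (0.5 equiv) gives lithium bis[4-(TBSO)phenyl]cuprate F7. This adds to purchased (R)-4-(TBSO)cyclopent-2-en-1-one anti to the siloxy group to give (3S,4R)-4-(TBSO)-3-[4-(TBSO)phenyl]cyclopentan-1-one F8. Loss of tert-butyldimethylsilanol under acid (aq AcOH/THF, 60 °C; no base, so the new γ-benzylic centre is not touched) moves the double bond to the other side of the carbonyl and gives enone 10, where the route is rejoined.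

**Further compounds**

F1 | step 7 | (1S,2S,3R)-2-[3,5-bis(TBSO)phenyl]-3-[4-(TBSO)phenyl]-5-oxocyclopentane-1-carbaldehyde | O=C[C@H]1C(=O)C[C@@H](c2ccc(O[Si](C)(C)C(C)(C)C)cc2)[C@@H]1c1cc(O[Si](C)(C)C(C)(C)C)cc(O[Si](C)(C)C(C)(C)C)c1
F2 | step 7 | (4S,5S)-3-acetyl-5-[3,5-bis(TBSO)phenyl]-4-[4-(TBSO)phenyl]-2-oxocyclopentane-1-carbaldehyde, C1 and C3 epimerisable | O=CC1C(=O)C(C(C)=O)[C@@H](c2ccc(O[Si](C)(C)C(C)(C)C)cc2)[C@@H]1c1cc(O[Si](C)(C)C(C)(C)C)cc(O[Si](C)(C)C(C)(C)C)c1
F3 | step 7 | (1R,5R,6S,7S)-6-[3,5-bis(TBSO)phenyl]-7-[4-(TBSO)phenyl]bicyclo[3.2.1]oct-3-ene-2,8-dione | O=C1C=C[C@H]2C(=O)[C@@H]1[C@@H](c1ccc(O[Si](C)(C)C(C)(C)C)cc1)[C@@H]2c1cc(O[Si](C)(C)C(C)(C)C)cc(O[Si](C)(C)C(C)(C)C)c1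
F4 | step 7 | (E)-2-{2-[4-(TBSO)phenyl]ethenyl}-4,4,5,5-tetramethyl-1,3,2-dioxaborolane | CC(C)(C)[Si](C)(C)Oc1ccc(/C=C/B2OC(C)(C)C(C)(C)O2)cc1
F5 | step 7 | 6-[3,5-bis(TBSO)phenyl]-7-[4-(TBSO)phenyl]-4-{(E)-2-[4-(TBSO)phenyl]ethenyl}bicyclo[3.2.1]octane-2,8-dione (3,4-dihydro derivative of 16, C4 not defined) | O=C1CC(/C=C/c2ccc(O[Si](C)(C)C(C)(C)C)cc2)[C@H]2C(=O)[C@@H]1[C@@H](c1ccc(O[Si](C)(C)C(C)(C)C)cc1)[C@@H]2c1cc(O[Si](C)(C)C(C)(C)C)cc(O[Si](C)(C)C(C)(C)C)c1
F6 | step 5 | {[(3S,4R)-3-[3,5-bis(TBSO)phenyl]-4-[4-(TBSO)phenyl]cyclopent-1-en-1-yl]oxy}trimethylsilane | C[Si](C)(C)OC1=C[C@@H](c2cc(O[Si](C)(C)C(C)(C)C)cc(O[Si](C)(C)C(C)(C)C)c2)[C@H](c2ccc(O[Si](C)(C)C(C)(C)C)cc2)C1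
F7 | step 3 | lithium bis[4-(TBSO)phenyl]cuprate | [Li+].CC(C)(C)[Si](C)(C)Oc1ccc([Cu-]c2ccc(O[Si](C)(C)C(C)(C)C)cc2)cc1
F8 | step 3 | (3S,4R)-4-(TBSO)-3-[4-(TBSO)phenyl]cyclopentan-1-one | O=C1C[C@@H](c2ccc(O[Si](C)(C)C(C)(C)C)cc2)[C@H](O[Si](C)(C)C(C)(C)C)C1
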